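**Plan** (guaiane numbering: C1–C5 five-membered ring with C1/C5 at the fusion, C5–C10 plus C1 seven-membered ring, C15 on C4, C14 on C10, C11(C12)(C13) on C7)
1. Retrosynthesis: the sulfate comes off C12–O first; the hydrogens at C4/C5 and C8/C9 are replaced by C4=C5 and C8=C9; then C7–C11 is cut, then C7=C8 (metathesis), C8–C9 (vinyl addition), C1–C10 (aldol), and the cyclopentenone (Stetter/aldol).
2. Enabling feature: C9 is a plain CH2 of the seven-membered ring, 1,3 to C7 and next to the C10 carbinol; as a temporary 9β allylic oxygen across C7=C8 it carries an O-benzyl lactate whose α-carbon is C11 and whose carbonyl is C12, so a [3,3] shift from O–C9 to C7 forms C7–C11.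
3. Forward: five-membered ring first, then C1–C10, then the seven-membered ring by ring-closing metathesis, then the side chain by Ireland–Claisen rearrangement, then saturation, deprotection and sulfation.
4. Stereochemistry: C10 from (R)-lactic acid (self-regeneration of the stereocentre through its pivalaldehyde acetal); C1 from the ketone face in the aldol; C9 from chelation-controlled vinylation; C7 from suprafacial transfer of the 9β C–O bond; C11 from the chelated (Z)-ketene acetal in a boat transition state; C4 and C5 together from hydrogenation directed by the C1 hydroxyl.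
5. Helpers removed later: the C9 oxygen (lost in the rearrangement), C8=C9 and C4=C5 (hydrogenated), the C12 acid level (reduced), the trimethylsilyl ethers (fluoride) and the benzyl ether (hydrogenolysis).

Key step: step 10

Remark: the target is drawn as the free hydrogen sulfate, so the last step ends with exchange of the pyridinium counter-ion for H+; the free acid is best kept cold and in solution.

**Step 1**
Reactants: 1 pent-4-enal; 2 but-3-en-2-one
Product: 3 non-8-ene-2,5-dione
Conditions: 3-benzyl-5-(2-hydroxyethyl)-4-methylthiazolium chloride (10 mol%), Et3N, EtOH, 80 °C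
Reagents that add atoms: none
Why: Stetter reaction, in which the thiazolium carbene turns the aldehyde into an acyl anion equivalent that adds in conjugate fashion to the enone to give the 1,4-diketone; no stereocentre is formed.

**Step 2**
Reactants: 3 non-8-ene-2,5-dione
Product: 4 2-allyl-3-methylcyclopent-2-en-1-one
Conditions: 2% aq. NaOH, EtOH, reflux
Reagents that add atoms: none
Why: intramolecular aldol condensation of a 2,5-dione, which should close through the C6 enolate onto the methyl ketone to give the tetrasubstituted cyclopentenone, as in the jasmone series.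

**Step 3**
Reactants: 5 (R)-lactic acid; 6 pivalaldehyde
Product: 7 (2R,5R)-2-tert-butyl-5-methyl-1,3-dioxolan-4-one (cis)
Conditions: p-TsOH (cat.), H2SO4 (cat.), pentane, reflux with azeotropic removal of water; recrystallisation from Et2O/pentane at −78 °C
Reagents that add atoms: none
Why: acid-catalysed acetalisation of an α-hydroxy acid, in which the cis acetal (new centre 2R, set relative to the lactate centre) should predominate and be purified by crystallisation.

**Step 4**
Reactants: 7 (2R,5R)-2-tert-butyl-5-methyl-1,3-dioxolan-4-one; 4 2-allyl-3-methylcyclopent-2-en-1-one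
Product: 9 (2R,5S)-2-tert-butyl-5-[(1S)-1-hydroxy-3-methyl-2-(prop-2-en-1-yl)cyclopent-2-en-1-yl]-5-methyl-1,3-dioxolan-4-one, via lithium enolate 8 (not isolated)
Conditions: LDA, THF, −78 °C; then 4, −78 °C; AcOH quench at −78 °C
Reagents that add atoms: none
Why: lithium enolate aldol addition in which the enolate should react anti to tert-butyl (setting C10), add 1,2 because the β-carbon of the enone is fully substituted, and select the ketone face through a closed lithium-bridged transition state that turns the substituted C5(allyl)=C4(Me) flank away from the dioxolanone ring (expected 1S, the least certain element of the route).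

**Step 5**
Reactants: 9 aldol adduct
Product: 10 (2R,5S)-2-tert-butyl-5-[(1S)-1-hydroxy-3-methyl-2-(prop-2-en-1-yl)cyclopent-2-en-1-yl]-5-methyl-1,3-dioxolan-4-ol (both C4 epimers)
Conditions: DIBAL-H (2.5 equiv), CH2Cl2, −78 °C; Rochelle salt work-up
Reagents that add atoms: none
Why: partial reduction of the lactone-type carbonyl to the lactol at low temperature, a known transformation of dioxolanones; the new hemiacetal centre is of no consequence.

**Step 6**
Reactants: 10 lactol
Product: 12 (2R,3S)-2-[(1S)-1-hydroxy-3-methyl-2-(prop-2-en-1-yl)cyclopent-2-en-1-yl]pent-4-ene-2,3-diol, via ring-opened hydroxy aldehyde 11 (not isolated)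
Conditions: CH2=CHMgBr (6 equiv), THF, −78 → 0 °C; aq. NH4Cl
Reagents that add atoms: vinylmagnesium bromide, C=C[Mg]Br
Why: Grignard addition to a lactol, in which the alkoxide opens to the α-alkoxido aldehyde with loss of pivalaldehyde and magnesium bridging C10–O and C9=O (chelation control) should direct the vinyl group to the face of the small C14 methyl, away from the C1 branch, to give 9S.

**Step 7**
Reactants: 12 diene triol
Product: 13 (1S,9S,10R)-11,12,13-trinorguaia-4,7-diene-1,9,10-triol (1-OH and 10-OH cis, 9-OH trans to both)
Conditions: [RuCl2(=CHPh)(H2IMes)(PCy3)] (5 mol%), CH2Cl2 (5 mM), 40 °C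
Reagents that add atoms: none
Why: ring-closing metathesis of the two monosubstituted alkenes should close the seven-membered ring at C7=C8 while the tetrasubstituted C4=C5 stays inert; no stereocentre is touched.

**Step 8**
Reactants: 13 bicyclic triol; 14 (2S)-2-(benzyloxy)propanoic acid
Product: 15 (1S,9S,10R)-1,10-dihydroxy-11,12,13-trinorguaia-4,7-dien-9-yl (2S)-2-(benzyloxy)propanoate
Conditions: DCC, DMAP (cat.), CH2Cl2, 0 °C → rt
Reagents that add atoms: none
Why: Steglich esterification, which should acylate only the secondary allylic C9 hydroxyl because the two tertiary hydroxyls are unreactive; C9 keeps its configuration and the lactate centre is erased later on enolisation.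

**Step 9**
Reactants: 15 diol ester
Product: 16 (1S,9S,10R)-1,10-bis(trimethylsilyloxy)-11,12,13-trinorguaia-4,7-dien-9-yl (2S)-2-(benzyloxy)propanoate
Conditions: TMSOTf, 2,6-lutidine, CH2Cl2, −78 → 0 °C
Reagents that add atoms: trimethylsilyl trifluoromethanesulfonate, C[Si](C)(C)OS(=O)(=O)C(F)(F)F
Why: silylation of the two tertiary alcohols under buffered conditions, which removes the free alkoxides that would otherwise cause acyl migration from C9–O to C10–O during enolisation.

**Step 10**
Reactants: 16 bis-silyl ester
Product: 19 (1S,7S,10R,11R)-11-(benzyloxy)-1,10-dihydroxyguaia-4,8-dien-12-oic acid, via silyl ketene acetal 17 (not isolated), via trimethylsilyl ester 18 (not isolated)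
Conditions: LDA, THF, −78 °C; TMSCl/Et3N, −78 → 50 °C; then TBAF, THF, rt; aq. NH4Cl
Reagents that add atoms: chlorotrimethylsilane, C[Si](C)(C)Cl (its silyl group is carried by 17 and 18 only and no atom of it remains in 19)
Why: LDA should form the lithium-chelated enolate of the α-benzyloxy ester (OBn cis to O–Li), TMSCl traps it as the (Z)-ketene acetal 17, and a concerted [3,3]-sigmatropic shift breaks O–C9 and forms C11–C7 across C9–C8=C7 to give silyl ester 18, after which fluoride removes all three silyl groups. The closest known reaction type is the Ireland–Claisen rearrangement of α-alkoxy (glycolate and lactate) esters of cyclic secondary allylic alcohols. No ring is closed; the six-membered array exists only in the pericyclic transition state. C7 is set by suprafacial transfer: the new bond forms on the β face from which the C9–O bond departs, so 9β-O gives 7β-C11 (7S in 19, 7R once C8=C9 is saturated). C11 is set by the ketene acetal geometry (OBn cis to OSiMe3, methyl cis to the allylic oxygen) combined with a boat transition state, which gives 11R. The step needs boat over chair, which is secured because the chair would place the OSiMe3 group of C12 over the β face of the seven-membered ring against the β-methyl C14 on C10; regiochemistry is unambiguous because C7=C8 is the only alkene allylic to the ester.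

**Step 11**
Reactants: 19 dihydroxy acid
Product: 20 (1S,7S,10R,11R)-11-(benzyloxy)guaia-4,8-diene-1,10,12-triol
Conditions: LiAlH4 (excess), THF, 0 °C → reflux; aq. NaOH work-up
Reagents that add atoms: none
Why: hydride reduction of the carboxylic acid to the primary alcohol C12–OH, with benzyl ether, alkenes and all stereocentres untouched.

**Step 12**
Reactants: 20 diene triol
Product: 21 (1S,4S,5S,7R,10R,11R)-11-(benzyloxy)guaiane-1,10,12-triol
Conditions: H2 (1–5 bar), [Ir(cod)(PCy3)(py)]PF6 (10 mol%), CH2Cl2, rt
Reagents that add atoms: none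
Why: hydroxyl-directed homogeneous hydrogenation, in which iridium bound to the allylic C1 hydroxyl (α face) should deliver both hydrogens syn to it across the tetrasubstituted C4=C5 (4S,5S; C15 cis to C6, cis ring fusion) while C8=C9 is saturated at the same time.

**Step 13**
Reactants: 21 benzyl ether triol
Product: 22 (1S,4S,5S,7R,10R,11R)-guaiane-1,10,11,12-tetrol
Conditions: H2 (1 bar), Pd(OH)2/C, EtOH, rt
Reagents that add atoms: none
Why: hydrogenolysis of the benzyl ether on a substrate that no longer holds an alkene or an allylic C–O bond.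

**Step 14**
Reactants: 22 tetraol
Product: 23 (1S,4S,5S,7R,10R,11R)-1,10,11-trihydroxyguaian-12-yl hydrogen sulfate (target)
Conditions: SO3·pyridine (1.3 equiv), pyridine, 0 °C → rt; then Dowex 50W (H+ form), H2O/MeOH, 0 °C
Reagents that add atoms: sulfur trioxide pyridine complex, O=S(=O)([O-])[n+]1ccccc1
Why: O-sulfation with a sulfur trioxide amine complex, which should take the single primary hydroxyl selectively over the three hindered tertiary ones.

**Compound list**
1 | pent-4-enal | C=CCCC=O | starting material
2 | but-3-en-2-one (methyl vinyl ketone) | CC(=O)C=C | starting material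
3 | non-8-ene-2,5-dione | CC(=O)CCC(=O)CCC=C | intermediate
4 | 2-allyl-3-methylcyclopent-2-en-1-one | CC1=C(CC=C)C(=O)CC1 | intermediate
5 | (R)-lactic acid | C[C@@H](O)C(=O)O | starting material
6 | pivalaldehyde | CC(C)(C)C=O | starting material
7 | (2R,5R)-2-tert-butyl-5-methyl-1,3-dioxolan-4-one | C[C@H]1O[C@@H](C(C)(C)C)OC1=O | intermediate
8 | lithium (2R)-2-tert-butyl-5-methyl-1,3-dioxol-4-olate | CC1=C([O-])O[C@H](C(C)(C)C)O1.[Li+] | intermediate
9 | (2R,5S)-2-tert-butyl-5-[(1S)-1-hydroxy-3-methyl-2-(prop-2-en-1-yl)cyclopent-2-en-1-yl]-5-methyl-1,3-dioxolan-4-one | CC1=C(CC=C)[C@@](O)(CC1)[C@]2(C)O[C@@H](C(C)(C)C)OC2=O | intermediate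
10 | (2R,5S)-2-tert-butyl-5-[(1S)-1-hydroxy-3-methyl-2-(prop-2-en-1-yl)cyclopent-2-en-1-yl]-5-methyl-1,3-dioxolan-4-ol (both C4 epimers) | CC1=C(CC=C)[C@@](O)(CC1)[C@]2(C)O[C@@H](C(C)(C)C)OC2O | intermediate
11 | (2S)-2-hydroxy-2-[(1S)-1-hydroxy-3-methyl-2-(prop-2-en-1-yl)cyclopent-2-en-1-yl]propanal (present as its bromomagnesium alkoxide) | CC1=C(CC=C)[C@@](O)(CC1)[C@](C)(O)C=O | intermediate
12 | (2R,3S)-2-[(1S)-1-hydroxy-3-methyl-2-(prop-2-en-1-yl)cyclopent-2-en-1-yl]pent-4-ene-2,3-diol | CC1=C(CC=C)[C@@](O)(CC1)[C@](C)(O)[C@@H](O)C=C | intermediate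
13 | (1S,9S,10R)-11,12,13-trinorguaia-4,7-diene-1,9,10-triol | CC1=C2CC=C[C@H](O)[C@@](C)(O)[C@]2(O)CC1 | intermediate
14 | (2S)-2-(benzyloxy)propanoic acid | C[C@H](OCc1ccccc1)C(=O)O | starting material
15 | (1S,9S,10R)-1,10-dihydroxy-11,12,13-trinorguaia-4,7-dien-9-yl (2S)-2-(benzyloxy)propanoate | CC1=C2CC=C[C@H](OC(=O)[C@H](C)OCc3ccccc3)[C@@](C)(O)[C@]2(O)CC1 | intermediate
16 | (1S,9S,10R)-1,10-bis(trimethylsilyloxy)-11,12,13-trinorguaia-4,7-dien-9-yl (2S)-2-(benzyloxy)propanoate | CC1=C2CC=C[C@H](OC(=O)[C@H](C)OCc3ccccc3)[C@@](C)(O[Si](C)(C)C)[C@]2(O[Si](C)(C)C)CC1 | intermediate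
17 | (Z)-silyl ketene acetal of 16 (benzyloxy cis to OSiMe3) | CC1=C2CC=C[C@H](O/C(O[Si](C)(C)C)=C(\C)OCc3ccccc3)[C@@](C)(O[Si](C)(C)C)[C@]2(O[Si](C)(C)C)CC1 | intermediate
18 | trimethylsilyl (1S,7S,10R,11R)-11-(benzyloxy)-1,10-bis(trimethylsilyloxy)guaia-4,8-dien-12-oate | CC1=C2C[C@H]([C@@](C)(OCc3ccccc3)C(=O)O[Si](C)(C)C)C=C[C@@](C)(O[Si](C)(C)C)[C@]2(O[Si](C)(C)C)CC1 | intermediate
19 | (1S,7S,10R,11R)-11-(benzyloxy)-1,10-dihydroxyguaia-4,8-dien-12-oic acid | CC1=C2C[C@H]([C@@](C)(OCc3ccccc3)C(=O)O)C=C[C@@](C)(O)[C@]2(O)CC1 | intermediate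
20 | (1S,7S,10R,11R)-11-(benzyloxy)guaia-4,8-diene-1,10,12-triol | CC1=C2C[C@H]([C@@](C)(OCc3ccccc3)CO)C=C[C@@](C)(O)[C@]2(O)CC1 | intermediate
21 | (1S,4S,5S,7R,10R,11R)-11-(benzyloxy)guaiane-1,10,12-triol | C[C@H]1CC[C@]2(O)[C@H]1C[C@H]([C@@](C)(OCc3ccccc3)CO)CC[C@@]2(C)O | intermediate
22 | (1S,4S,5S,7R,10R,11R)-guaiane-1,10,11,12-tetrol | C[C@H]1CC[C@]2(O)[C@H]1C[C@H]([C@@](C)(O)CO)CC[C@@]2(C)O | intermediate
23 | (1S,4S,5S,7R,10R,11R)-1,10,11-trihydroxyguaian-12-yl hydrogen sulfate | C[C@H]1CC[C@]2(O)[C@H]1C[C@H]([C@@](C)(O)COS(=O)(=O)O)CC[C@@]2(C)O | target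

**Count**
Total steps: 14. Longest linear sequence: 13 steps (steps 1, 2 and 4–14, from pent-4-enal and methyl vinyl ketone); the lactic acid branch (step 3) joins at step 4.

**Steps most likely to fail**

Step 4. What may go wrong: poor discrimination between the two faces of the enone carbonyl (mixture of C1 epimers), or loss of adduct through retro-aldol cleavage of the tertiary aldolate on warming. Fallback, setting out from 7 (through enolate 8) and returning at 9: the enolate is added to 2-bromo-3-methylcyclopent-2-en-1-one F1 instead of 4. The bromine is a larger and more polar flank than the allyl-bearing carbon, so the two sides of the carbonyl should be differentiated more strongly in the same sense, and the more electrophilic carbonyl should hold the adduct better. The resulting bromo carbinol F2 is then joined to the allyl group by Stille coupling with allyltributylstannane (Pd2(dba)3, AsPh3, CuI, DMF) to give 9.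

Step 10. What may go wrong: leakage through the chair transition state (C11 epimer), or slow rearrangement of the hindered ketene acetal with competing ester cleavage. Fallback, setting out from 16 and returning at 22: the C7–C11 bond is made by palladium-catalysed allylic alkylation (Tsuji–Trost), with C11 controlled by an auxiliary and not by transition-state shape. (2S,5S)-2-tert-butyl-5-methyl-1,3-dioxolan-4-one F3 (made like 7 from (S)-lactic acid and 6) is converted with LDA into its lithium enolate F4 and combined with 16 and Pd(PPh3)4 in THF. The C9 carboxylate is ionised with inversion, and the enolate attacks anti to palladium at the less hindered C7 terminus (net retention, 7β) and anti to its own tert-butyl group (11R), to give C7-alkylated dioxolanone F5. LiAlH4 followed by TBAF gives diene tetraol F6, which is hydrogenated as in step 12 to give 22.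

Step 12. What may go wrong: incomplete or face-unselective saturation of the tetrasubstituted C4=C5 (catalyst deactivation by the triol, or ionisation of the tertiary allylic alcohols by the acidic iridium hydride). Fallback, setting out from 20 and returning at 22: the two alkenes are treated separately and the face is set by adsorption, not by chelation. Hydrogenation over Pd(OH)2/C in EtOAc containing Et3N removes the benzyl group and saturates C8=C9 to give 4-ene tetraol F7. Hydrogenation of F7 over Rh/Al2O3 under pressure in EtOH should then add hydrogen from the α face, which carries the anchoring hydroxyls and is not shielded by C14 and the C7 side chain, to give 22.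

**Further compounds**
F1 | step 4 | 2-bromo-3-methylcyclopent-2-en-1-one | CC1=C(Br)C(=O)CC1
F2 | step 4 | (2R,5S)-5-[(1R)-2-bromo-1-hydroxy-3-methylcyclopent-2-en-1-yl]-2-tert-butyl-5-methyl-1,3-dioxolan-4-one | CC1=C(Br)[C@@](O)(CC1)[C@]2(C)O[C@@H](C(C)(C)C)OC2=O
F3 | step 10 | (2S,5S)-2-tert-butyl-5-methyl-1,3-dioxolan-4-one | C[C@@H]1O[C@H](C(C)(C)C)OC1=O
F4 | step 10 | lithium (2S)-2-tert-butyl-5-methyl-1,3-dioxol-4-olate | CC1=C([O-])O[C@@H](C(C)(C)C)O1.[Li+]
F5 | step 10 | (2S,5R)-2-tert-butyl-5-methyl-5-[(1S,7S,10R)-1,10-bis(trimethylsilyloxy)-11,12,13-trinorguaia-4,8-dien-7-yl]-1,3-dioxolan-4-one | CC1=C2C[C@H]([C@@]3(C)O[C@H](C(C)(C)C)OC3=O)C=C[C@@](C)(O[Si](C)(C)C)[C@]2(O[Si](C)(C)C)CC1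
F6 | step 10 | (1S,7S,10R,11R)-guaia-4,8-diene-1,10,11,12-tetrol | CC1=C2C[C@H]([C@@](C)(O)CO)C=C[C@@](C)(O)[C@]2(O)CC1
F7 | step 12 | (1S,7R,10R,11R)-guai-4-ene-1,10,11,12-tetrol | CC1=C2C[C@H]([C@@](C)(O)CO)CC[C@@](C)(O)[C@]2(O)CC1
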